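**Retrosynthetic overview**
- Ring C is closed last: the target comes from the enaminone of a MOM-protected deoxybenzoin (acid closes O1–C2, expels HNMe2 and removes all MOM groups).
- The deoxybenzoin comes from Lemieux–Johnson cleavage of a 2-(2-arylallyl)phenol. Its ring B–CH2 bond (the future C1′–C3 bond) is made by an aromatic Claisen [3,3] rearrangement of the 2-(ring A aryl)allyl ether of the chiral dihydrobenzofuran-4-ol.
- The allyl ether comes from a Mitsunobu coupling of that phenol with 2-[2,4,6-tris(MOMO)phenyl]allyl alcohol (Negishi coupling of metalated phloroglucinol tris-MOM ether with 2-bromoallyl alcohol).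
- The dihydrobenzofuranol comes from a Mitsunobu 5-exo closure (inversion) of a 2-substituted resorcinol diol, made by MeMgBr addition to an α-hydroxy ester, itself from Cu-catalysed opening of methyl (S)-glycidate (the only stereocentre, bought) by 2-metalated resorcinol bis-MOM ether.
- Ring order: rings B and A are bought as resorcinol and phloroglucinol ethers; the dihydrofuran ring is formed first, ring C last.

Assumption: 1,3-bis(methoxymethoxy)benzene and 1,3,5-tris(methoxymethoxy)benzene are bought as such (each is otherwise one MOMCl step from resorcinol or phloroglucinol); benzofuran positions are numbered O1, C2, C3, C3a, C4–C7, C7a.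

**Route**

Step 1
Reactants: 1 1,3-bis(methoxymethoxy)benzene; 2 methyl (2S)-oxirane-2-carboxylate
Product: 5 methyl (2S)-3-[2,6-bis(methoxymethoxy)phenyl]-2-hydroxypropanoate, via aryllithium 3 (not isolated), via arylmagnesium bromide 4 (not isolated)
Conditions: n-BuLi, THF, 0 °C; MgBr2·OEt2, 0 °C; CuI (10 mol %), then 2, −40 → −20 °C; H2O work-up
Reagents that add atoms: none
Why: Directed ortho-lithiation between the two OMOM groups, Li→Mg exchange and CuI-catalysed SN2 opening of the epoxide at its CH2 terminus attach the three-carbon unit to ring B, and the bought stereocentre is not touched and stays (S).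

Step 2
Reactants: 5 methyl (2S)-3-[2,6-bis(methoxymethoxy)phenyl]-2-hydroxypropanoate
Product: 7 (2S)-1-[2,6-bis(methoxymethoxy)phenyl]-3-methylbutane-2,3-diol, via methyl ketone 6 (not isolated)
Conditions: MeMgBr (4 equiv), THF, 0 °C → rt; H2O work-up
Reagents that add atoms: methylmagnesium bromide, C[Mg]Br
Why: Double Grignard addition to the ester builds the dimethylcarbinol, while the adjacent stereocentre sits next to a magnesium alkoxide, is not enolised and stays (S).

Step 3
Reactants: 7 (2S)-1-[2,6-bis(methoxymethoxy)phenyl]-3-methylbutane-2,3-diol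
Product: 8 2-[(2S)-2,3-dihydroxy-3-methylbutyl]benzene-1,3-diol
Conditions: HCl (2 M), MeOH, rt
Reagents that add atoms: none
Why: Acid-catalysed acetal exchange with methanol removes both MOM ethers under conditions too mild to ionise the tertiary alcohol, so the stereocentre is unchanged.

Step 4
Reactants: 8 2-[(2S)-2,3-dihydroxy-3-methylbutyl]benzene-1,3-diol
Product: 9 (2R)-2-(2-hydroxypropan-2-yl)-2,3-dihydro-1-benzofuran-4-ol
Conditions: PPh3, DIAD, THF, 0 °C → rt
Reagents that add atoms: none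
Why: Intramolecular Mitsunobu etherification activates only the secondary alcohol and either of the two equivalent phenols closes the ring 5-exo-tet by SN2, so the bought (S) centre is inverted to the (R) centre of the target.

Step 5
Reactants: 10 1,3,5-tris(methoxymethoxy)benzene; 11 2-bromoprop-2-en-1-ol
Product: 14 2-[2,4,6-tris(methoxymethoxy)phenyl]prop-2-en-1-ol, via aryllithium 12 (not isolated), via arylzinc chloride 13 (not isolated)
Conditions: n-BuLi, THF, 0 °C; ZnCl2, 0 °C → rt; then 11, Pd(OAc)2 (2 mol %), SPhos (4 mol %), THF, 50 °C; H2O work-up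
Reagents that add atoms: none
Why: Directed ortho-lithiation, Li→Zn transmetalation and Negishi cross-coupling (oxidative addition of the vinyl bromide to zerovalent palladium; SPhos handles the di-ortho-substituted arylzinc and the free OH) give the allylic alcohol that carries ring A.

Step 6
Reactants: 9 (2R)-2-(2-hydroxypropan-2-yl)-2,3-dihydro-1-benzofuran-4-ol; 14 2-[2,4,6-tris(methoxymethoxy)phenyl]prop-2-en-1-ol
Product: 15 2-[(2R)-4-({2-[2,4,6-tris(methoxymethoxy)phenyl]prop-2-en-1-yl}oxy)-2,3-dihydro-1-benzofuran-2-yl]propan-2-ol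
Conditions: PPh3, DIAD, THF, 0 °C → rt
Reagents that add atoms: none
Why: Intermolecular Mitsunobu etherification of the phenol with the primary allylic alcohol (SN2 and SN2′ give the same ether, the tertiary alcohol is inert) makes the allyl aryl ether without involving the stereocentre.

Step 7
Reactants: 15 2-[(2R)-4-({2-[2,4,6-tris(methoxymethoxy)phenyl]prop-2-en-1-yl}oxy)-2,3-dihydro-1-benzofuran-2-yl]propan-2-ol
Product: 17 (2R)-2-(2-hydroxypropan-2-yl)-5-{2-[2,4,6-tris(methoxymethoxy)phenyl]prop-2-en-1-yl}-2,3-dihydro-1-benzofuran-4-ol, via ortho-dienone 16 (not isolated)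
Conditions: PhNEt2, 190 °C (sealed tube), 5 h
Reagents that add atoms: none
Why: In this aromatic Claisen rearrangement the concerted [3,3] shift can deliver the allyl terminus only to C5, the single free ortho position (C3a is blocked), and tautomerisation of the dienone gives the phenol with the new ring B–CH2 bond, with no bond to the stereocentre broken.

Step 8
Reactants: 17 (2R)-2-(2-hydroxypropan-2-yl)-5-{2-[2,4,6-tris(methoxymethoxy)phenyl]prop-2-en-1-yl}-2,3-dihydro-1-benzofuran-4-ol
Product: 18 2-[(2R)-4-(methoxymethoxy)-5-{2-[2,4,6-tris(methoxymethoxy)phenyl]prop-2-en-1-yl}-2,3-dihydro-1-benzofuran-2-yl]propan-2-ol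
Conditions: MOMCl, K2CO3, DMF, 0 °C → rt
Reagents that add atoms: chloromethyl methyl ether, COCCl
Why: Williamson-type O-alkylation of the phenoxide (K2CO3 does not deprotonate the tertiary alcohol) masks the future 2′-OH so that it cannot condense with the ketone or the enaminone later.

Step 9
Reactants: 18 2-[(2R)-4-(methoxymethoxy)-5-{2-[2,4,6-tris(methoxymethoxy)phenyl]prop-2-en-1-yl}-2,3-dihydro-1-benzofuran-2-yl]propan-2-ol
Product: 20 2-[(2R)-2-(2-hydroxypropan-2-yl)-4-(methoxymethoxy)-2,3-dihydro-1-benzofuran-5-yl]-1-[2,4,6-tris(methoxymethoxy)phenyl]ethan-1-one, via diol 19 (not isolated)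
Conditions: OsO4 (2 mol %), NaIO4 (4 equiv), 2,6-lutidine, dioxane/H2O 3:1, rt
Reagents that add atoms: sodium periodate, [Na+].[O-]I(=O)(=O)=O
Why: Lemieux–Johnson oxidation (catalytic dihydroxylation of the 1,1-disubstituted alkene, then periodate cleavage of the diol) turns the methylene into the deoxybenzoin ketone without attacking the electron-rich arenes.

Step 10
Reactants: 20 2-[(2R)-2-(2-hydroxypropan-2-yl)-4-(methoxymethoxy)-2,3-dihydro-1-benzofuran-5-yl]-1-[2,4,6-tris(methoxymethoxy)phenyl]ethan-1-one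
Product: 21 3-(dimethylamino)-2-[(2R)-2-(2-hydroxypropan-2-yl)-4-(methoxymethoxy)-2,3-dihydro-1-benzofuran-5-yl]-1-[2,4,6-tris(methoxymethoxy)phenyl]prop-2-en-1-one
Conditions: DMF-DMA (5 equiv), toluene, 100 °C
Reagents that add atoms: N,N-dimethylformamide dimethyl acetal, COC(OC)N(C)C
Why: Condensation of the doubly activated benzylic CH2 with the amide acetal (enaminone formation) installs the one carbon that becomes C2 of the chromone.

Step 11
Reactants: 21 3-(dimethylamino)-2-[(2R)-2-(2-hydroxypropan-2-yl)-4-(methoxymethoxy)-2,3-dihydro-1-benzofuran-5-yl]-1-[2,4,6-tris(methoxymethoxy)phenyl]prop-2-en-1-one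
Product: 23 5,7-dihydroxy-3-[(2R)-4-hydroxy-2-(2-hydroxypropan-2-yl)-2,3-dihydro-1-benzofuran-5-yl]-4H-chromen-4-one, via MOM-protected isoflavone 22 (not isolated)
Conditions: HCl (3 M), MeOH/THF, rt 2 h, then 50 °C
Reagents that add atoms: none
Why: The MOM ether ortho to the ketone is cleaved first (chelation-assisted), the freed phenol closes ring C by conjugate addition–elimination of dimethylamine, and warming removes the remaining MOM ethers, while the ether stereocentre cannot epimerise.

**Compound list**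

1 | 1,3-bis(methoxymethoxy)benzene | COCOc1cccc(OCOC)c1 | starting material
2 | methyl (2S)-oxirane-2-carboxylate (methyl (S)-glycidate) | COC(=O)[C@@H]1CO1 | starting material
3 | [2,6-bis(methoxymethoxy)phenyl]lithium (not isolated) | [Li]c1c(OCOC)cccc1OCOC | intermediate
4 | bromido[2,6-bis(methoxymethoxy)phenyl]magnesium (not isolated) | Br[Mg]c1c(OCOC)cccc1OCOC | intermediate
5 | methyl (2S)-3-[2,6-bis(methoxymethoxy)phenyl]-2-hydroxypropanoate | COC(=O)[C@@H](O)Cc1c(OCOC)cccc1OCOC | intermediate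
6 | (3S)-4-[2,6-bis(methoxymethoxy)phenyl]-3-hydroxybutan-2-one (not isolated) | CC(=O)[C@@H](O)Cc1c(OCOC)cccc1OCOC | intermediate
7 | (2S)-1-[2,6-bis(methoxymethoxy)phenyl]-3-methylbutane-2,3-diol | CC(C)(O)[C@@H](O)Cc1c(OCOC)cccc1OCOC | intermediate
8 | 2-[(2S)-2,3-dihydroxy-3-methylbutyl]benzene-1,3-diol | CC(C)(O)[C@@H](O)Cc1c(O)cccc1O | intermediate
9 | (2R)-2-(2-hydroxypropan-2-yl)-2,3-dihydro-1-benzofuran-4-ol | CC(C)(O)[C@H]1Cc2c(O)cccc2O1 | intermediate
10 | 1,3,5-tris(methoxymethoxy)benzene | COCOc1cc(OCOC)cc(OCOC)c1 | starting material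
11 | 2-bromoprop-2-en-1-ol | C=C(Br)CO | starting material
12 | [2,4,6-tris(methoxymethoxy)phenyl]lithium (not isolated) | [Li]c1c(OCOC)cc(OCOC)cc1OCOC | intermediate
13 | chlorido[2,4,6-tris(methoxymethoxy)phenyl]zinc (not isolated) | Cl[Zn]c1c(OCOC)cc(OCOC)cc1OCOC | intermediate
14 | 2-[2,4,6-tris(methoxymethoxy)phenyl]prop-2-en-1-ol | C=C(CO)c1c(OCOC)cc(OCOC)cc1OCOC | intermediate
15 | 2-[(2R)-4-({2-[2,4,6-tris(methoxymethoxy)phenyl]prop-2-en-1-yl}oxy)-2,3-dihydro-1-benzofuran-2-yl]propan-2-ol | CC(C)(O)[C@H]1Cc2c(OCC(=C)c3c(OCOC)cc(OCOC)cc3OCOC)cccc2O1 | intermediate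
16 | (2R)-2-(2-hydroxypropan-2-yl)-5-{2-[2,4,6-tris(methoxymethoxy)phenyl]prop-2-en-1-yl}-2,3-dihydro-1-benzofuran-4(5H)-one (not isolated; C5 epimers, transient) | CC(C)(O)[C@H]1CC2=C(C=CC(CC(=C)c3c(OCOC)cc(OCOC)cc3OCOC)C2=O)O1 | intermediate
17 | (2R)-2-(2-hydroxypropan-2-yl)-5-{2-[2,4,6-tris(methoxymethoxy)phenyl]prop-2-en-1-yl}-2,3-dihydro-1-benzofuran-4-ol | CC(C)(O)[C@H]1Cc2c(O)c(CC(=C)c3c(OCOC)cc(OCOC)cc3OCOC)ccc2O1 | intermediate
18 | 2-[(2R)-4-(methoxymethoxy)-5-{2-[2,4,6-tris(methoxymethoxy)phenyl]prop-2-en-1-yl}-2,3-dihydro-1-benzofuran-2-yl]propan-2-ol | CC(C)(O)[C@H]1Cc2c(OCOC)c(CC(=C)c3c(OCOC)cc(OCOC)cc3OCOC)ccc2O1 | intermediate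
19 | 3-[(2R)-2-(2-hydroxypropan-2-yl)-4-(methoxymethoxy)-2,3-dihydro-1-benzofuran-5-yl]-2-[2,4,6-tris(methoxymethoxy)phenyl]propane-1,2-diol (not isolated; both carbinol epimers) | CC(C)(O)[C@H]1Cc2c(OCOC)c(CC(O)(CO)c3c(OCOC)cc(OCOC)cc3OCOC)ccc2O1 | intermediate
20 | 2-[(2R)-2-(2-hydroxypropan-2-yl)-4-(methoxymethoxy)-2,3-dihydro-1-benzofuran-5-yl]-1-[2,4,6-tris(methoxymethoxy)phenyl]ethan-1-one | CC(C)(O)[C@H]1Cc2c(OCOC)c(CC(=O)c3c(OCOC)cc(OCOC)cc3OCOC)ccc2O1 | intermediate
21 | 3-(dimethylamino)-2-[(2R)-2-(2-hydroxypropan-2-yl)-4-(methoxymethoxy)-2,3-dihydro-1-benzofuran-5-yl]-1-[2,4,6-tris(methoxymethoxy)phenyl]prop-2-en-1-one (alkene geometry not fixed) | CC(C)(O)[C@H]1Cc2c(OCOC)c(C(=CN(C)C)C(=O)c3c(OCOC)cc(OCOC)cc3OCOC)ccc2O1 | intermediate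
22 | 3-[(2R)-2-(2-hydroxypropan-2-yl)-4-(methoxymethoxy)-2,3-dihydro-1-benzofuran-5-yl]-5,7-bis(methoxymethoxy)-4H-chromen-4-one (not isolated) | CC(C)(O)[C@H]1Cc2c(OCOC)c(-c3coc4cc(OCOC)cc(OCOC)c4c3=O)ccc2O1 | intermediate
23 | 5,7-dihydroxy-3-[(2R)-4-hydroxy-2-(2-hydroxypropan-2-yl)-2,3-dihydro-1-benzofuran-5-yl]-4H-chromen-4-one | CC(C)(O)[C@H]1Cc2c(ccc(-c3coc4cc(O)cc(O)c4c3=O)c2O)O1 | target

**Step count and weak points**

Total: 11 steps. Longest linear sequence: 10 steps (1 → 2 → 3 → 4 → 6 → 7 → 8 → 9 → 10 → 11); step 5 is a one-step side branch.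

Step 4 is the first risk. The neighbouring tertiary hydroxyl can divert the activated secondary alcohol into an epoxide, and opening of that epoxide by the phenol would give net retention and erode the enantiomeric purity. The fallback sets out from 7. The secondary alcohol alone is mesylated (MsCl, Et3N, CH2Cl2, −10 °C) to give the secondary mesylate F1. The MOM ethers are then removed (HCl, MeOH, rt) to give the resorcinol mesylate F2. K2CO3 in acetone at rt lets a phenoxide displace the mesylate 5-exo-tet with inversion, and the route is rejoined at 9.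

Step 7 is the second risk. The bulky, electron-rich 2-aryl group may slow the [3,3] shift so that para migration, or cyclisation of the product phenol onto the styrene, competes. The fallback sets out from 9 and keeps the Claisen step but brings ring A in afterwards:
- O-allylation (allyl bromide, K2CO3, acetone) gives the allyl ether F3.
- Heating (PhNEt2, 190 °C) gives the 5-allylphenol F4.
- MOMCl/K2CO3 gives the MOM ether F5.
- OsO4/NaIO4/2,6-lutidine cleaves it to the arylacetaldehyde F6.
- The arylcerium reagent F7, made from 12 and CeCl3 in THF at −78 °C and used in excess, adds without enolising the aldehyde to give the carbinol F8.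
- Dess–Martin periodinane oxidises F8, and the route is rejoined at 20.

Step 11 is the third risk. If the 2′-OMOM group is lost before ring C has closed, the free 2′-OH can trap the enaminone carbon as a 3-aroylbenzofuran; the tertiary alcohol also limits how strong the acid can be. The fallback sets out from 20. One MOM ether ortho to the ketone is removed selectively (dilute HCl, MeOH, 0 °C → rt, or MgBr2·OEt2 in CH2Cl2) to give the 2-hydroxy ketone F9. DMF-DMA (THF, 60 °C) then gives an enaminone that cyclises at once under neutral conditions while the 2′-oxygen is still protected. The route is rejoined at 22, now isolated, which is deprotected with HCl/MeOH at 50 °C to 23.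

Further compounds
F1 | step 4 | (2S)-1-[2,6-bis(methoxymethoxy)phenyl]-3-hydroxy-3-methylbutan-2-yl methanesulfonate | CC(C)(O)[C@@H](OS(C)(=O)=O)Cc1c(OCOC)cccc1OCOC
F2 | step 4 | (2S)-1-(2,6-dihydroxyphenyl)-3-hydroxy-3-methylbutan-2-yl methanesulfonate | CC(C)(O)[C@@H](OS(C)(=O)=O)Cc1c(O)cccc1O
F3 | step 7 | 2-[(2R)-4-(prop-2-en-1-yloxy)-2,3-dihydro-1-benzofuran-2-yl]propan-2-ol | CC(C)(O)[C@H]1Cc2c(OCC=C)cccc2O1
F4 | step 7 | (2R)-2-(2-hydroxypropan-2-yl)-5-(prop-2-en-1-yl)-2,3-dihydro-1-benzofuran-4-ol | CC(C)(O)[C@H]1Cc2c(O)c(CC=C)ccc2O1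
F5 | step 7 | 2-[(2R)-4-(methoxymethoxy)-5-(prop-2-en-1-yl)-2,3-dihydro-1-benzofuran-2-yl]propan-2-ol | CC(C)(O)[C@H]1Cc2c(OCOC)c(CC=C)ccc2O1
F6 | step 7 | [(2R)-2-(2-hydroxypropan-2-yl)-4-(methoxymethoxy)-2,3-dihydro-1-benzofuran-5-yl]acetaldehyde | CC(C)(O)[C@H]1Cc2c(OCOC)c(CC=O)ccc2O1
F7 | step 7 | dichlorido[2,4,6-tris(methoxymethoxy)phenyl]cerium | Cl[Ce](Cl)c1c(OCOC)cc(OCOC)cc1OCOC
F8 | step 7 | 2-[(2R)-2-(2-hydroxypropan-2-yl)-4-(methoxymethoxy)-2,3-dihydro-1-benzofuran-5-yl]-1-[2,4,6-tris(methoxymethoxy)phenyl]ethan-1-ol (both carbinol epimers) | CC(C)(O)[C@H]1Cc2c(OCOC)c(CC(O)c3c(OCOC)cc(OCOC)cc3OCOC)ccc2O1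
F9 | step 11 | 1-[2-hydroxy-4,6-bis(methoxymethoxy)phenyl]-2-[(2R)-2-(2-hydroxypropan-2-yl)-4-(methoxymethoxy)-2,3-dihydro-1-benzofuran-5-yl]ethan-1-one | CC(C)(O)[C@H]1Cc2c(OCOC)c(CC(=O)c3c(O)cc(OCOC)cc3OCOC)ccc2O1
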